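**Retrosynthetic overview**

1. The target has one ring, the oxolan-2-one O1–C2(=O)–C3–C4–C5. The strategy rests on the adjacent carbons C3 (tertiary OH and 4-hydroxy-3-methoxybenzyl) and C4 (3,4-dimethoxybenzyl): their two benzylic carbons are trans, and the C3 oxygen is cis to the C4 benzyl group.
2. Late stage: both benzyl ethers are removed by hydrogenolysis, the C5 methylene comes from a C5 menthyloxy acetal (borohydride–hydroxide, relactonisation), and the veratryl CH2 comes from an aryl dithiane (Raney Ni).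
3. Key disconnection: the C4–C(dithiane) and C3–CH2Ar bonds, made in one flask on the intact ring by conjugate addition of the lithiated veratryl dithiane to a (5R)-3-benzyloxy-5-menthyloxybutenolide and benzylation of the resulting α-benzyloxy enolate; the C3 oxygen is already in the acceptor.
4. The acceptor comes from furfural and (−)-menthol: photooxygenation, acetalisation with crystallisation of the (5R)-epimer, cis-dihydroxylation, acetylation–elimination to the enol acetate, and O-benzylation of the enol.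
5. Ring order: the lactone ring is present from step 1 and no other ring is built; it is only opened and reclosed when the acetal is reduced.

Key step: step 9

Assumption: reagents approach the 5-menthyloxybutenolide ring anti to the nearest ring substituent, and the acetal that crystallises from (−)-menthol is the (5R)-epimer. In the names below, "menthyl" is (1R,2S,5R)-2-isopropyl-5-methylcyclohexyl.

**Route**

Step 1
Reactants: 1 furfural
Product: 2 5-hydroxyfuran-2(5H)-one (racemic hemiacetal)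
Conditions: O2, hν (visible), methylene blue (cat.), MeOH, rt
Reagents that add atoms: oxygen, O=O
Why: Singlet-oxygen [4+2] cycloaddition to the furan gives the 2,5-endoperoxide, which methanol fragments with loss of the formyl carbon as methyl formate (dye-sensitised photooxygenation of furfural), leaving C5 as a labile, racemic hemiacetal.

Step 2
Reactants: 2 5-hydroxyfuran-2(5H)-one; 3 (1R,2S,5R)-menthol
Product: 4 (5R)-5-(menthyloxy)furan-2(5H)-one
Conditions: p-TsOH (cat.), toluene, reflux, Dean–Stark; crystallisation from petroleum ether, mother liquor re-equilibrated with acid and recrystallised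
Reagents that add atoms: none
Why: Acid-catalysed acetalisation of the pseudo-acid gives both C5 epimers, which interconvert through the acyloxocarbenium ion while the (5R)-epimer crystallises (crystallisation-induced diastereomer transformation), and this sets C5.

Step 3
Reactants: 4 (5R)-5-(menthyloxy)furan-2(5H)-one
Product: 5 (3S,4R,5R)-3,4-dihydroxy-5-(menthyloxy)oxolan-2-one
Conditions: OsO4 (2 mol%), N-methylmorpholine N-oxide, acetone/H2O, rt
Reagents that add atoms: N-methylmorpholine N-oxide, C[N+]1([O-])CCOCC1; water, O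
Why: Upjohn cis-dihydroxylation of the C3=C4 bond should occur on the face anti to the C5 menthyloxy group; both new stereocentres are removed again in step 4, so this selectivity only affects handling.

Step 4
Reactants: 5 (3S,4R,5R)-3,4-dihydroxy-5-(menthyloxy)oxolan-2-one
Product: 7 (5R)-3-acetoxy-5-(menthyloxy)furan-2(5H)-one, via 3,4-diacetate 6 (not isolated)
Conditions: Ac2O (3 equiv), Et3N (5 equiv), DMAP (cat.), CH2Cl2, 0 °C→rt
Reagents that add atoms: acetic anhydride, CC(=O)OC(C)=O
Why: O-Acetylation is followed by E1cB β-elimination of the C4 acetate through the lactone enolate at C3, the usual behaviour of acylated α,β-dihydroxy lactones, which gives the enol acetate and leaves C5 untouched.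

Step 5
Reactants: 7 (5R)-3-acetoxy-5-(menthyloxy)furan-2(5H)-one
Product: 9 (5R)-3-(benzyloxy)-5-(menthyloxy)furan-2(5H)-one, via potassium enolate 8 (not isolated)
Conditions: K2CO3, MeOH (3 equiv), BnBr, DMF, 0 °C→rt
Reagents that add atoms: benzyl bromide, BrCc1ccccc1
Why: Carbonate-mediated methanolysis of the activated enol ester frees the 3-oxidobutenolide (the enolate of the α-keto lactone), which is O-benzylated in situ (Williamson alkylation of an acidic enol, as with isotetronic acids); no stereocentre is formed and the weak base should not touch C5–H.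

Step 6
Reactants: 10 3,4-dimethoxybenzaldehyde
Product: 11 2-(3,4-dimethoxyphenyl)-1,3-dithiane
Conditions: propane-1,3-dithiol, BF3·OEt2 (cat.), CH2Cl2, 0 °C→rt
Reagents that add atoms: propane-1,3-dithiol, SCCCS
Why: Lewis acid-catalysed dithioacetalisation of an aromatic aldehyde.

Step 7
Reactants: 12 4-(benzyloxy)-3-methoxybenzaldehyde
Product: 13 [4-(benzyloxy)-3-methoxyphenyl]methanol
Conditions: NaBH4, MeOH, 0 °C
Reagents that add atoms: none
Why: Borohydride reduction of an aryl aldehyde to the benzylic alcohol.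

Step 8
Reactants: 13 [4-(benzyloxy)-3-methoxyphenyl]methanol
Product: 14 4-(benzyloxy)-3-methoxybenzyl bromide
Conditions: PBr3, Et2O, 0 °C; used freshly prepared
Reagents that add atoms: phosphorus tribromide, BrP(Br)Br
Why: Bromide displaces the phosphite ester of the benzylic alcohol (SN2); the electron-rich benzylic bromide is labile and is therefore used at once.

Step 9
Reactants: 11 2-(3,4-dimethoxyphenyl)-1,3-dithiane; 9 (5R)-3-(benzyloxy)-5-(menthyloxy)furan-2(5H)-one; 14 4-(benzyloxy)-3-methoxybenzyl bromide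
Product: 17 (3S,4R,5R)-3-(benzyloxy)-3-[4-(benzyloxy)-3-methoxybenzyl]-4-[2-(3,4-dimethoxyphenyl)-1,3-dithian-2-yl]-5-(menthyloxy)oxolan-2-one, via 2-lithiodithiane 15 (not isolated), via lithium enolate 16 (not isolated)
Conditions: 11, n-BuLi, THF, −78→−20 °C; add 9, −78 °C; then DMPU, 14, −78 °C→rt; aq. NH4Cl
Reagents that add atoms: none
Why: Proposed new method: the 2-lithio-2-aryl-1,3-dithiane 15, a soft acyl anion equivalent, should add 1,4 to C4 of butenolide 9 on the face opposite the C5 menthyloxy group to give the α-benzyloxy lithium enolate 16, which is then C-benzylated at C3 by bromide 14 (SN2) on the face opposite the new, very bulky C4 dithianyl group. The closest known reaction is the tandem conjugate addition of lithiated aryl dithianes to (5R)-5-menthyloxy-2(5H)-furanone followed by enolate benzylation; what is new is the 3-benzyloxy group, which makes C4 less electrophilic and turns the alkylation into the formation of an oxygen-bearing quaternary carbon. No ring closes in this step. C4 (R) is controlled by the C5 acetal stereocentre (anti addition) and C3 (S) by the C4 substituent (anti alkylation), so the two carbon substituents end trans and the benzyloxy group cis to the dithianyl group, as the target needs. The step needs 1,4-addition to win over 1,2-addition at C2 and over deprotonation at C5, which the soft, hindered dithiane anion in THF at −78 °C should secure, and C- over O-alkylation of the enolate, which the reactive benzylic bromide with DMPU should secure.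

Step 10
Reactants: 17 (3S,4R,5R)-3-(benzyloxy)-3-[4-(benzyloxy)-3-methoxybenzyl]-4-[2-(3,4-dimethoxyphenyl)-1,3-dithian-2-yl]-5-(menthyloxy)oxolan-2-one
Product: 18 (3S,4R,5R)-3-(benzyloxy)-3-[4-(benzyloxy)-3-methoxybenzyl]-4-(3,4-dimethoxybenzyl)-5-(menthyloxy)oxolan-2-one
Conditions: Raney Ni (W-2, deactivated by brief reflux in acetone), EtOH/THF, rt
Reagents that add atoms: none
Why: Mozingo-type reductive desulfurisation turns the dithioketal carbon into the benzylic CH2 without touching a stereocentre, and deactivated nickel at room temperature should spare the benzyl ethers.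

Step 11
Reactants: 18 (3S,4R,5R)-3-(benzyloxy)-3-[4-(benzyloxy)-3-methoxybenzyl]-4-(3,4-dimethoxybenzyl)-5-(menthyloxy)oxolan-2-one
Product: 21 (3S,4S)-3-(benzyloxy)-3-[4-(benzyloxy)-3-methoxybenzyl]-4-(3,4-dimethoxybenzyl)oxolan-2-one, via aldehyde carboxylate 19 (not isolated), via hydroxy carboxylate 20 (not isolated)
Conditions: NaBH4 (excess), KOH, EtOH/H2O, 0 °C→rt; then 2 M HCl to pH 2, rt
Reagents that add atoms: none
Why: Hydroxide opens the acylal-type lactone to a carboxylate and a hemiacetal that loses menthoxide, borohydride reduces the aldehyde as it forms, and acidification relactonises the γ-hydroxy acid onto the untouched C2 carboxyl (saponification, carbonyl reduction, lactonisation), so the carbonyl stays next to the quaternary C3 and C4 is only briefly α to an aldehyde.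

Step 12
Reactants: 21 (3S,4S)-3-(benzyloxy)-3-[4-(benzyloxy)-3-methoxybenzyl]-4-(3,4-dimethoxybenzyl)oxolan-2-one
Product: 22 trachelogenin, (3S,4S)-4-(3,4-dimethoxybenzyl)-3-hydroxy-3-(4-hydroxy-3-methoxybenzyl)oxolan-2-one
Conditions: H2 (1 atm), 10% Pd/C, EtOAc/EtOH, rt
Reagents that add atoms: none
Why: Catalytic hydrogenolysis cleaves the aryl benzyl ether and the tertiary alkyl benzyl ether at their O–CH2Ph bonds; C3 is not benzylic, so its C–O bond and configuration are kept.

**Compound list**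

1 | furfural | O=Cc1ccco1 | starting material
2 | 5-hydroxyfuran-2(5H)-one (racemic) | OC1OC(=O)C=C1 | intermediate
3 | (1R,2S,5R)-menthol | CC(C)[C@@H]1CC[C@@H](C)C[C@H]1O | starting material
4 | (5R)-5-(menthyloxy)furan-2(5H)-one | CC(C)[C@@H]1CC[C@@H](C)C[C@H]1O[C@@H]1OC(=O)C=C1 | intermediate
5 | (3S,4R,5R)-3,4-dihydroxy-5-(menthyloxy)oxolan-2-one | CC(C)[C@@H]1CC[C@@H](C)C[C@H]1O[C@@H]1OC(=O)[C@@H](O)[C@H]1O | intermediate
6 | (3S,4R,5R)-3,4-diacetoxy-5-(menthyloxy)oxolan-2-one | CC(C)[C@@H]1CC[C@@H](C)C[C@H]1O[C@@H]1OC(=O)[C@@H](OC(C)=O)[C@H]1OC(C)=O | intermediate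
7 | (5R)-3-acetoxy-5-(menthyloxy)furan-2(5H)-one | CC(C)[C@@H]1CC[C@@H](C)C[C@H]1O[C@@H]1OC(=O)C(OC(C)=O)=C1 | intermediate
8 | potassium (5R)-5-(menthyloxy)-2-oxo-2,5-dihydrofuran-3-olate | CC(C)[C@@H]1CC[C@@H](C)C[C@H]1O[C@@H]1OC(=O)C([O-])=C1.[K+] | intermediate
9 | (5R)-3-(benzyloxy)-5-(menthyloxy)furan-2(5H)-one | CC(C)[C@@H]1CC[C@@H](C)C[C@H]1O[C@@H]1OC(=O)C(OCc2ccccc2)=C1 | intermediate
10 | 3,4-dimethoxybenzaldehyde | COc1ccc(C=O)cc1OC | starting material
11 | 2-(3,4-dimethoxyphenyl)-1,3-dithiane | COc1ccc(C2SCCCS2)cc1OC | intermediate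
12 | 4-(benzyloxy)-3-methoxybenzaldehyde | COc1cc(C=O)ccc1OCc1ccccc1 | starting material
13 | [4-(benzyloxy)-3-methoxyphenyl]methanol | COc1cc(CO)ccc1OCc1ccccc1 | intermediate
14 | 4-(benzyloxy)-3-methoxybenzyl bromide | COc1cc(CBr)ccc1OCc1ccccc1 | intermediate
15 | 2-(3,4-dimethoxyphenyl)-2-lithio-1,3-dithiane | COc1ccc(C2([Li])SCCCS2)cc1OC | intermediate
16 | lithium enolate of (4R,5R)-3-(benzyloxy)-4-[2-(3,4-dimethoxyphenyl)-1,3-dithian-2-yl]-5-(menthyloxy)oxolan-2-one | CC(C)[C@@H]1CC[C@@H](C)C[C@H]1O[C@@H]1OC(O[Li])=C(OCc2ccccc2)[C@H]1C2(SCCCS2)c2ccc(OC)c(OC)c2 | intermediate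
17 | (3S,4R,5R)-3-(benzyloxy)-3-[4-(benzyloxy)-3-methoxybenzyl]-4-[2-(3,4-dimethoxyphenyl)-1,3-dithian-2-yl]-5-(menthyloxy)oxolan-2-one | CC(C)[C@@H]1CC[C@@H](C)C[C@H]1O[C@@H]1OC(=O)[C@](OCc2ccccc2)(Cc2ccc(OCc3ccccc3)c(OC)c2)[C@H]1C2(SCCCS2)c2ccc(OC)c(OC)c2 | intermediate
18 | (3S,4R,5R)-3-(benzyloxy)-3-[4-(benzyloxy)-3-methoxybenzyl]-4-(3,4-dimethoxybenzyl)-5-(menthyloxy)oxolan-2-one | CC(C)[C@@H]1CC[C@@H](C)C[C@H]1O[C@@H]1OC(=O)[C@](OCc2ccccc2)(Cc2ccc(OCc3ccccc3)c(OC)c2)[C@H]1Cc1ccc(OC)c(OC)c1 | intermediate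
19 | potassium (2S,3R)-2-(benzyloxy)-2-[4-(benzyloxy)-3-methoxybenzyl]-3-(3,4-dimethoxybenzyl)-4-oxobutanoate | O=C[C@H](Cc1ccc(OC)c(OC)c1)[C@@](OCc1ccccc1)(Cc1ccc(OCc2ccccc2)c(OC)c1)C(=O)[O-].[K+] | intermediate
20 | potassium (2S,3S)-2-(benzyloxy)-2-[4-(benzyloxy)-3-methoxybenzyl]-3-(3,4-dimethoxybenzyl)-4-hydroxybutanoate | OC[C@H](Cc1ccc(OC)c(OC)c1)[C@@](OCc1ccccc1)(Cc1ccc(OCc2ccccc2)c(OC)c1)C(=O)[O-].[K+] | intermediate
21 | (3S,4S)-3-(benzyloxy)-3-[4-(benzyloxy)-3-methoxybenzyl]-4-(3,4-dimethoxybenzyl)oxolan-2-one | COc1cc(C[C@@]2(OCc3ccccc3)C(=O)OC[C@@H]2Cc2ccc(OC)c(OC)c2)ccc1OCc1ccccc1 | intermediate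
22 | trachelogenin, (3S,4S)-4-(3,4-dimethoxybenzyl)-3-hydroxy-3-(4-hydroxy-3-methoxybenzyl)oxolan-2-one | COc1cc(C[C@@]2(O)C(=O)OC[C@@H]2Cc2ccc(OC)c(OC)c2)ccc1O | target

**Step count and risks**

Total: 12 steps. Longest linear sequence: 9 steps (steps 1–5 and 9–12).

Steps most likely to fail:

1. Step 9 (the proposed new method). The benzyloxy group at C3 donates into the C3=C4 bond, so conjugate addition may lose to 1,2-addition at C2 or to deprotonation at C5, and the hindered tetrasubstituted enolate may revert by retro-conjugate addition before it is benzylated. The fallback uses known chemistry, brings in the C3 oxygen after the conjugate addition and still adds carbon last at C3; it sets out from 4 and 11 and comes back at 17. Lithiated 11 (n-BuLi, THF, −78 °C) is added to the unsubstituted butenolide 4 and the enolate is protonated with aq. NH4Cl, the known anti conjugate addition, to give (4R,5R)-4-[2-(3,4-dimethoxyphenyl)-1,3-dithian-2-yl]-5-(menthyloxy)oxolan-2-one F1. Enolate hydroxylation (LiN(SiMe3)2, THF, −78 °C; 2-(phenylsulfonyl)-3-phenyloxaziridine) should give (3R,4R,5R)-4-[2-(3,4-dimethoxyphenyl)-1,3-dithian-2-yl]-3-hydroxy-5-(menthyloxy)oxolan-2-one F2, whose C3 configuration does not matter because it is erased later. O-Benzylation (NaH, BnBr, Bu4NI, THF/DMF, 0 °C) gives (3R,4R,5R)-3-(benzyloxy)-4-[2-(3,4-dimethoxyphenyl)-1,3-dithian-2-yl]-5-(menthyloxy)oxolan-2-one F3. Deprotonation with LiN(i-Pr)2 (THF, −78 °C) then produces enolate 16 directly, and benzylation with 14 and DMPU as in step 9 rejoins the route at 17.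

2. Step 11. Opening of the hindered lactone by hydroxide may be slow, and the transient aldehyde can enolise, which would epimerise C4 or expel benzyloxide from C3 before reduction. The fallback never places a carbonyl next to C4; it sets out from 18 and comes back at 21. LiAlH4 (THF, 0 °C→rt) reduces the lactone and the acetal to (2S,3S)-2-(benzyloxy)-2-[4-(benzyloxy)-3-methoxybenzyl]-3-(3,4-dimethoxybenzyl)butane-1,4-diol F4. TBSCl and imidazole (CH2Cl2, 0 °C) silylate the less hindered C4 hydroxyl and leave the neopentyl one, giving (2S,3S)-2-(benzyloxy)-2-[4-(benzyloxy)-3-methoxybenzyl]-4-[(tert-butyldimethylsilyl)oxy]-3-(3,4-dimethoxybenzyl)butan-1-ol F5. Dess–Martin periodinane (CH2Cl2, NaHCO3) gives the non-enolisable aldehyde (2S,3S)-2-(benzyloxy)-2-[4-(benzyloxy)-3-methoxybenzyl]-4-[(tert-butyldimethylsilyl)oxy]-3-(3,4-dimethoxybenzyl)butanal F6, and Pinnick oxidation (NaClO2, NaH2PO4, 2-methyl-2-butene, t-BuOH/H2O) gives (2S,3S)-2-(benzyloxy)-2-[4-(benzyloxy)-3-methoxybenzyl]-4-[(tert-butyldimethylsilyl)oxy]-3-(3,4-dimethoxybenzyl)butanoic acid F7. Desilylation with Bu4NF (THF) and acidic work-up lactonises the γ-hydroxy acid to 21.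

3. Step 5. The free 3-oxidobutenolide may open by β-elimination at C5, be benzylated on C4 in place of oxygen, or lose its C5 configuration, and methoxide may add to the butenolide. The fallback puts the benzyl group on before the double bond is made, so no free enolate is formed; it sets out from 5 and comes back at 9. Neutral double benzylation of diol 5 (2-benzyloxy-1-methylpyridinium triflate, MgO, PhCF3, 85 °C) gives (3S,4R,5R)-3,4-bis(benzyloxy)-5-(menthyloxy)oxolan-2-one F8. DBU (CH2Cl2, 0 °C→rt) then eliminates benzyl alcohol from C4 by the E1cB path known for O-benzylated aldonolactones and gives 9.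

**Further compounds**

F1 | step 9 | (4R,5R)-4-[2-(3,4-dimethoxyphenyl)-1,3-dithian-2-yl]-5-(menthyloxy)oxolan-2-one | CC(C)[C@@H]1CC[C@@H](C)C[C@H]1O[C@@H]1OC(=O)C[C@H]1C1(SCCCS1)c1ccc(OC)c(OC)c1
F2 | step 9 | (3R,4R,5R)-4-[2-(3,4-dimethoxyphenyl)-1,3-dithian-2-yl]-3-hydroxy-5-(menthyloxy)oxolan-2-one | CC(C)[C@@H]1CC[C@@H](C)C[C@H]1O[C@@H]1OC(=O)[C@H](O)[C@H]1C1(SCCCS1)c1ccc(OC)c(OC)c1
F3 | step 9 | (3R,4R,5R)-3-(benzyloxy)-4-[2-(3,4-dimethoxyphenyl)-1,3-dithian-2-yl]-5-(menthyloxy)oxolan-2-one | CC(C)[C@@H]1CC[C@@H](C)C[C@H]1O[C@@H]1OC(=O)[C@H](OCc2ccccc2)[C@H]1C1(SCCCS1)c1ccc(OC)c(OC)c1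
F4 | step 11 | (2S,3S)-2-(benzyloxy)-2-[4-(benzyloxy)-3-methoxybenzyl]-3-(3,4-dimethoxybenzyl)butane-1,4-diol | OC[C@H](Cc1ccc(OC)c(OC)c1)[C@@](OCc1ccccc1)(Cc1ccc(OCc2ccccc2)c(OC)c1)CO
F5 | step 11 | (2S,3S)-2-(benzyloxy)-2-[4-(benzyloxy)-3-methoxybenzyl]-4-[(tert-butyldimethylsilyl)oxy]-3-(3,4-dimethoxybenzyl)butan-1-ol | CC(C)(C)[Si](C)(C)OC[C@H](Cc1ccc(OC)c(OC)c1)[C@@](OCc1ccccc1)(Cc1ccc(OCc2ccccc2)c(OC)c1)CO
F6 | step 11 | (2S,3S)-2-(benzyloxy)-2-[4-(benzyloxy)-3-methoxybenzyl]-4-[(tert-butyldimethylsilyl)oxy]-3-(3,4-dimethoxybenzyl)butanal | CC(C)(C)[Si](C)(C)OC[C@H](Cc1ccc(OC)c(OC)c1)[C@@](OCc1ccccc1)(Cc1ccc(OCc2ccccc2)c(OC)c1)C=O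
F7 | step 11 | (2S,3S)-2-(benzyloxy)-2-[4-(benzyloxy)-3-methoxybenzyl]-4-[(tert-butyldimethylsilyl)oxy]-3-(3,4-dimethoxybenzyl)butanoic acid | CC(C)(C)[Si](C)(C)OC[C@H](Cc1ccc(OC)c(OC)c1)[C@@](OCc1ccccc1)(Cc1ccc(OCc2ccccc2)c(OC)c1)C(=O)O
F8 | step 5 | (3S,4R,5R)-3,4-bis(benzyloxy)-5-(menthyloxy)oxolan-2-one | CC(C)[C@@H]1CC[C@@H](C)C[C@H]1O[C@@H]1OC(=O)[C@@H](OCc2ccccc2)[C@H]1OCc1ccccc1
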